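## Analysis of the target

The target 23 is a γ-butyrolactone, numbered here O1, C2 (carbonyl), C3, C4, C5 (the systematic names below number the ring from the other side). C3 carries an exocyclic methylene, C4 a free carboxyl group, and C5 an unbranched thirteen-carbon chain ending in a primary acetate. C4 (S) and C5 (R) are the only stereocentres; they are adjacent and their substituents are trans on the ring. The α-methylene lactone is a Michael acceptor. The C4–H is α to the acid and allylic to the methylene, so base or hot acylating media can move the double bond into the ring and erase C4. The acetate tolerates neither alkoxide nor enolate chemistry. The difficulty is therefore to set two contiguous stereocentres at the head of a featureless lipid chain, and to bring acid, methylene lactone and acetate through the last steps in a workable order. The strategy rests on the C4–C5 bond: C4 bears a carboxyl carbon and a CH2 (C3) leading to the lactone carbonyl C2, and C5 bears oxygen. If the C5–O1 bond is carried as a C–Si bond, C4–C5 is the bond made in a [3,3] shift of an allyl ester enolate, the C4 carboxyl is the rearranged ester carbon, and C3/C2 are the other half of a succinic acid unit.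

## Retrosynthetic reasoning

The O–acetyl bond of 23 is cut first, giving hydroxy acid 22. The acetate would survive neither the hot magnesium alkoxide medium needed to introduce the methylene group nor the amide base of the rearrangement, so it must come last. The forward step has to acylate a primary alcohol next to a free acid and a methylene lactone without base.

The exocyclic C3=CH2 bond of 22 is removed next, giving the saturated lactone acid 20 by way of the C3-carboxylated lactone 21. The methylene lactone is the most fragile group of the molecule and is best made from a robust precursor at a late stage. Forward, the free C4 acid must be tolerated while C3 alone is activated, which a carboxylation and decarboxylative one-carbon condensation achieves.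

The O1–C2 lactone bond of 20 is opened to the γ-hydroxy amide 19, whose amide nitrogen leaves as 11 on closure. The C–O bond at the carbinol of 19 is then traced back to the C–Si bond of 18. Silicon is inert to the carbanion chemistry that precedes it and is replaced by oxygen with retention, so the configuration of C5 can be fixed long before the oxygen appears.

Compound 18 differs from 17 only by saturation of an alkene and loss of a benzyl group, so both are assigned to one hydrogenation. The alkene has to be removed at this point anyway, because an allylsilane would not survive the electrophile and peracid that convert C–Si into C–O.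

The C2–C3 bond of 17 (the future C4–C5 bond) is the only bond that joins the two stereocentres, so it is the bond to cut. Cutting it and reconnecting the carboxyl oxygen to the far allyl terminus leads to ester 13, through enolate 14, ketene acetal 15 and silyl ester 16. This makes both stereocentres in one step from a single carbinol stereocentre. Any other cut (C3–C4, or C5 to the chain) would require them to be set one after the other. Forward, the rearrangement must enolize only the ester side of a succinic acid derivative, fix the enolate geometry, and pass through a chair.

The ester bond of 13 is cut to allylic alcohol 9 and amide acid 12, and 12 to anhydride 10 and amine 11. A tertiary amide is chosen as the second carboxyl derivative for three reasons: its α-CH2 is much less acidic than the ester α-CH2, it cannot form an imide, and it is later displaced by the C5 hydroxyl.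

The (E)-vinylsilane of 9 comes from alkyne 8 by trans-reduction. The carbinol of 8 comes from ketone 7 by enantioselective reduction, and 7 from racemic alcohol 6. The bond between the carbinol carbon and the alkyne in 6 is cut to aldehyde 3 and acetylide 5, made from 4. This places the single reagent-controlled stereocentre on a substrate class for which such reductions are dependable.

Aldehyde 3 is the oxidation product of alcohol 2, which comes from the symmetric diol 1 by monoprotection. The twelve carbons of 1 plus the two alkyne carbons of 4 give C5 and the whole side chain.

## Alternatives that were turned down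

Alternative 1: The C3–C4 bond is traced to a cyclopropane, and the ring to an aromatic furan. Forward, the copper carbene from ethyl diazoacetate A2 (chiral bis(oxazoline) ligand) adds to the unsubstituted double bond of methyl furan-2-carboxylate A1 and gives the bicyclic cyclopropane A3. Ozonolysis of the enol ether of A3, addition of a chain nucleophile to the aldehyde so formed, and base-induced retro-aldol opening with lactonization then give a trans lactone carrying a formyl group at C4. In its favour, the absolute configuration comes from a catalyst acting on two commodity chemicals, and the trans relation follows from the ring-opening sequence. Against it for this target: the chain must be added as a nucleophile to a sensitive cyclopropane aldehyde, with facial selectivity that depends on the substrate. A thirteen-carbon chain with a terminal oxygen can hardly be added in one piece, so allylation, cross-metathesis and hydrogenation would be needed, followed by aldehyde oxidation and the same late methylenation. It is stronger than the chosen strategy in the origin of chirality (catalytic, from achiral feedstocks). The chosen strategy instead carries the complete chain from the first step and sets C4 and C5 together through one well-understood chair.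

Alternative 2: The O1–C2 and C2–C3 bonds are cut together. Forward, the anti homopropargylic alcohol A4 takes up carbon monoxide A5 under palladium catalysis and closes directly to the α-methylene lactone A6. In its favour, the lactone and its exocyclic methylene arise in one step under conditions that a primary acetate survives, so neither a late methylenation nor a late acetylation is needed; on this point it is stronger than the chosen route. Against it, the key step creates neither stereocentre. Both must already be present in A4, so the stereochemical problem is only moved to an earlier, separate reaction. After the key step, the silyloxymethyl group on C4 must also be unmasked and oxidized through an aldehyde to the acid, next to the exocyclic alkene. That aldehyde has an acidic C4–H and is set up for migration of the double bond into the ring, with loss of C4. The chosen strategy keeps C4 at the acid oxidation level throughout and forms the stereodiad in its key step, at the price of a conventional end-game.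

Alternative 3: The C4–carboxyl bond is cut. Forward, the carbon dioxide radical anion generated from potassium formate A8 (organic photocatalyst, thiol hydrogen-atom donor, blue light) adds in a Giese addition to C4 of the (R)-butenolide A7 and gives the trans acid A9. In its favour, it is the shortest of the four plans: the acid enters at the correct oxidation level and the trans relation should follow from attack anti to the C5 chain. It is stronger than the chosen route in step and redox economy. Against it, C5 must come from a separately prepared enantiopure butenolide whose γ-hydrogen is acidic, so A7 can racemize through its dienolate. Electron transfer to the unsubstituted acceptor can compete with addition and give simple reduction. A9 already carries the acetate, which the magnesium alkoxide medium of the later methylenation would cleave, so a protecting-group detour would be needed after all. The chosen strategy is longer, but both stereocentres derive from one catalyst-set carbinol by a pericyclic step of a known class, and the order of the sensitive groups is settled from the outset.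

Key step: step 9

Remark on the chemistry: the (S,S)-configured ruthenium catalyst of step 5 is assumed to give the (S)-carbinol 8, as it does with other alkynyl ketones; if the sense were opposite, the (R,R)-complex would be used.

## Route

Step 1
Reactants: 1 dodecane-1,12-diol
Product: 2 12-(benzyloxy)dodecan-1-ol
Conditions: NaH (1.0 equiv), BnBr (1.0 equiv), 1 (3 equiv), THF/DMF, 0 °C → rt; unreacted 1 recovered
Reagents that add atoms: benzyl bromide, BrCc1ccccc1
Why: Williamson ether synthesis; with the symmetric diol in excess the monoalkoxide should be benzylated mainly once, and the diol is easily separated and reused.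

Step 2
Reactants: 2 12-(benzyloxy)dodecan-1-ol
Product: 3 12-(benzyloxy)dodecanal
Conditions: TEMPO (10 mol %), PhI(OAc)2 (1.1 equiv), CH2Cl2, rt
Reagents that add atoms: none
Why: Oxoammonium-mediated oxidation of a primary alcohol stops at the aldehyde, and the benzyl ether is inert to it.

Step 3
Reactants: 3 12-(benzyloxy)dodecanal; 4 ethynyl(dimethyl)phenylsilane
Product: 6 rac-14-(benzyloxy)-1-[dimethyl(phenyl)silyl]tetradec-1-yn-3-ol, via lithium acetylide 5 (not isolated)
Conditions: 4, n-BuLi (1.05 equiv), THF, −78 °C; then 3, −78 → 0 °C; H2O
Reagents that add atoms: none
Why: 1,2-Addition of a lithium acetylide to an unhindered aldehyde; the racemic carbinol is acceptable because this centre is removed in step 4 and reset in step 5.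

Step 4
Reactants: 6 rac-14-(benzyloxy)-1-[dimethyl(phenyl)silyl]tetradec-1-yn-3-ol
Product: 7 14-(benzyloxy)-1-[dimethyl(phenyl)silyl]tetradec-1-yn-3-one
Conditions: Dess–Martin periodinane (1.2 equiv), CH2Cl2, rt
Reagents that add atoms: none
Why: Dess–Martin oxidation of a propargylic alcohol to the ynone under near-neutral conditions, which leave the alkynyl–silicon bond and the benzyl ether untouched.

Step 5
Reactants: 7 14-(benzyloxy)-1-[dimethyl(phenyl)silyl]tetradec-1-yn-3-one
Product: 8 (S)-14-(benzyloxy)-1-[dimethyl(phenyl)silyl]tetradec-1-yn-3-ol
Conditions: Ru[(S,S)-TsNCHPhCHPhNH](p-cymene) (1 mol %, base-free amido complex), i-PrOH, 25 °C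
Reagents that add atoms: none
Why: Noyori-type asymmetric transfer hydrogenation; hydride from ruthenium and a proton from the ligand NH are delivered in a six-membered transition state in which the alkynyl group takes the position an aryl group takes with aryl ketones, which should give the (S)-carbinol, and no base is added so that the alkynyl–silicon bond is not cleaved.

Step 6
Reactants: 8 (S)-14-(benzyloxy)-1-[dimethyl(phenyl)silyl]tetradec-1-yn-3-ol
Product: 9 (S,E)-14-(benzyloxy)-1-[dimethyl(phenyl)silyl]tetradec-1-en-3-ol
Conditions: NaAlH2(OCH2CH2OCH3)2 (1.5 equiv), Et2O, 0 °C → rt; aq. potassium sodium tartrate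
Reagents that add atoms: none
Why: Alkoxide-directed trans-hydroalumination of the propargylic alcohol and protonolysis of the vinylalanate should give the (E)-vinylsilane; the carbinol centre is not touched.

Step 7
Reactants: 10 succinic anhydride; 11 dimethylamine
Product: 12 4-(dimethylamino)-4-oxobutanoic acid
Conditions: 11 (2 M in THF, 1.0 equiv), THF, 0 °C → rt
Reagents that add atoms: none
Why: Ring-opening aminolysis of a cyclic anhydride gives the amide acid directly, and the carboxylate formed cannot react further under these conditions.

Step 8
Reactants: 9 (S,E)-14-(benzyloxy)-1-[dimethyl(phenyl)silyl]tetradec-1-en-3-ol; 12 4-(dimethylamino)-4-oxobutanoic acid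
Product: 13 (S,E)-14-(benzyloxy)-1-[dimethyl(phenyl)silyl]tetradec-1-en-3-yl 4-(dimethylamino)-4-oxobutanoate
Conditions: DCC (1.2 equiv), DMAP (10 mol %), CH2Cl2, 0 °C → rt
Reagents that add atoms: none
Why: Steglich esterification; the carbinol C–O bond is not broken, so configuration and alkene geometry are retained, and the tertiary amide cannot close to an imide.

Step 9
Reactants: 13 (S,E)-14-(benzyloxy)-1-[dimethyl(phenyl)silyl]tetradec-1-en-3-yl 4-(dimethylamino)-4-oxobutanoate
Product: 17 (2R,3R,E)-16-(benzyloxy)-2-[2-(dimethylamino)-2-oxoethyl]-3-[dimethyl(phenyl)silyl]hexadec-4-enoic acid, via lithium enolate 14 (not isolated), via silyl ketene acetal 15 (not isolated), via trimethylsilyl ester 16 (not isolated)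
Conditions: lithium diisopropylamide (1.2 equiv), THF/DMPU 4:1, −78 °C; Me3SiCl/Et3N (1.5 equiv), −78 °C → rt, then 45 °C; 1 M HCl
Reagents that add atoms: none
Why: Lithium diisopropylamide removes a proton from the ester α-CH2 of 13, which is more acidic and faster to deprotonate than the amide α-CH2; in THF with the polar cosolvent the enolate 14 should form with the amide-bearing CH2 cis to O–Li, and silylation fixes this geometry in ketene acetal 15. On warming, 15 undergoes a concerted suprafacial [3,3]-sigmatropic shift through a six-membered chair transition state, in which the C2–C3 bond of 17 forms as the allylic C–O bond breaks; the silyl ester 16 so formed is hydrolysed to 17 on work-up. The closest known reaction type is the Ireland–Claisen rearrangement of esters of enantioenriched (E)-γ-silyl allylic alcohols to 2-substituted 3-silyl-4-enoic acids, here with a succinamate in place of a simple alkanoate. No ring is closed. C3 is controlled by the (S)-carbinol and the (E)-vinylsilane: the eleven-carbon chain sits equatorial at the carbinol carbon and silicon equatorial at the other allyl terminus, so the new bond forms on the face of the allyl unit from which oxygen departs, which gives 3R and an E alkene. C2 is controlled by the ketene acetal geometry: the CH2CONMe2 arm cis to the silyloxy group is equatorial in the chair, which gives 2R and thus the 2,3-syn pair that becomes trans in the lactone. The step needs regioselective enolization (secured by the ester/amide acidity gap, low temperature and immediate silylation), one enolate geometry (polar cosolvent, with lithium coordination by the amide carbonyl acting in the same direction) and chair over boat (normal for an acyclic E-allyl ester).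

Step 10
Reactants: 17 (2R,3R,E)-16-(benzyloxy)-2-[2-(dimethylamino)-2-oxoethyl]-3-[dimethyl(phenyl)silyl]hexadec-4-enoic acid
Product: 18 (2R,3R)-2-[2-(dimethylamino)-2-oxoethyl]-3-[dimethyl(phenyl)silyl]-16-hydroxyhexadecanoic acid
Conditions: H2 (1 atm), 10% Pd/C, EtOH, rt
Reagents that add atoms: none
Why: Heterogeneous hydrogenation saturates the disubstituted alkene and hydrogenolyses the benzyl ether in one operation; the alkene must be removed before step 11, whose electrophile and peracid would attack an allylsilane.

Step 11
Reactants: 18 (2R,3R)-2-[2-(dimethylamino)-2-oxoethyl]-3-[dimethyl(phenyl)silyl]-16-hydroxyhexadecanoic acid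
Product: 20 (2R,3S)-2-(13-hydroxytridecyl)-5-oxooxolane-3-carboxylic acid, via hydroxy amide acid 19 (not isolated)
Conditions: KBr (1.5 equiv), AcOOH (32% in AcOH), NaOAc, AcOH, 0 °C → rt; aq. Na2S2O3; then 2 M HCl, THF, 60 °C
Reagents that add atoms: peracetic acid, CC(=O)OO
Why: Fleming–Tamao oxidation: ipso-bromodesilylation removes the phenyl group, peracid adds to silicon and the alkyl group migrates from silicon to oxygen with retention, so the C–Si bond becomes the C–OH bond of 19 with unchanged configuration. Warm aqueous acid then lets this hydroxyl attack the γ-amide carbonyl and expel dimethylamine, closing the five-membered lactone in preference to a four-membered ring at the carboxyl group.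

Step 12
Reactants: 20 (2R,3S)-2-(13-hydroxytridecyl)-5-oxooxolane-3-carboxylic acid
Product: 22 (2R,3S)-2-(13-hydroxytridecyl)-4-methylidene-5-oxooxolane-3-carboxylic acid, via lactone diacid 21 (not isolated)
Conditions: CH3OMgOCO2CH3 (2 M in DMF, excess), 130 °C; 6 M HCl, 0 °C, extraction; then 37% aq. HCHO, PhNHMe, NaOAc, AcOH, rt
Reagents that add atoms: formaldehyde, C=O
Why: Magnesium methyl carbonate carboxylates the lactone α-carbon through a chelated magnesium enolate while the neighbouring acid is masked as its carboxylate; the malonic half-acid 21 then undergoes a decarboxylative Mannich condensation with formaldehyde and the secondary amine, which eliminates to the exocyclic alkene without touching either stereocentre.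

Step 13
Reactants: 22 (2R,3S)-2-(13-hydroxytridecyl)-4-methylidene-5-oxooxolane-3-carboxylic acid
Product: 23 (2R,3S)-2-(13-acetoxytridecyl)-4-methylidene-5-oxooxolane-3-carboxylic acid
Conditions: vinyl acetate (5 equiv), immobilized Candida antarctica lipase B, t-BuOMe, 30 °C
Reagents that add atoms: vinyl acetate, C=COC(C)=O
Why: Lipase-catalysed transesterification through an acyl-enzyme should acetylate the unhindered primary alcohol irreversibly, because the vinyl alcohol set free tautomerizes; the medium is neutral, so the ring acid is not activated and the exocyclic double bond is not moved into the ring.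

## Compound list

1 | dodecane-1,12-diol | OCCCCCCCCCCCCO | starting material
2 | 12-(benzyloxy)dodecan-1-ol | OCCCCCCCCCCCCOCc1ccccc1 | intermediate
3 | 12-(benzyloxy)dodecanal | O=CCCCCCCCCCCCOCc1ccccc1 | intermediate
4 | ethynyl(dimethyl)phenylsilane | C#C[Si](C)(C)c1ccccc1 | starting material
5 | {[dimethyl(phenyl)silyl]ethynyl}lithium | [Li]C#C[Si](C)(C)c1ccccc1 | intermediate
6 | rac-14-(benzyloxy)-1-[dimethyl(phenyl)silyl]tetradec-1-yn-3-ol | OC(CCCCCCCCCCCOCc1ccccc1)C#C[Si](C)(C)c1ccccc1 | intermediate
7 | 14-(benzyloxy)-1-[dimethyl(phenyl)silyl]tetradec-1-yn-3-one | O=C(CCCCCCCCCCCOCc1ccccc1)C#C[Si](C)(C)c1ccccc1 | intermediate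
8 | (S)-14-(benzyloxy)-1-[dimethyl(phenyl)silyl]tetradec-1-yn-3-ol | O[C@@H](CCCCCCCCCCCOCc1ccccc1)C#C[Si](C)(C)c1ccccc1 | intermediate
9 | (S,E)-14-(benzyloxy)-1-[dimethyl(phenyl)silyl]tetradec-1-en-3-ol | O[C@@H](CCCCCCCCCCCOCc1ccccc1)/C=C/[Si](C)(C)c1ccccc1 | intermediate
10 | succinic anhydride (oxolane-2,5-dione) | O=C1CCC(=O)O1 | starting material
11 | dimethylamine | CNC | starting material
12 | 4-(dimethylamino)-4-oxobutanoic acid | CN(C)C(=O)CCC(=O)O | intermediate
13 | (S,E)-14-(benzyloxy)-1-[dimethyl(phenyl)silyl]tetradec-1-en-3-yl 4-(dimethylamino)-4-oxobutanoate | CN(C)C(=O)CCC(=O)O[C@@H](CCCCCCCCCCCOCc1ccccc1)/C=C/[Si](C)(C)c1ccccc1 | intermediate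
14 | lithium enolate of 13 at the ester α-carbon, amide-bearing CH2 cis to O–Li | [Li]O/C(=C\CC(=O)N(C)C)O[C@@H](CCCCCCCCCCCOCc1ccccc1)/C=C/[Si](C)(C)c1ccccc1 | intermediate
15 | (Z)-trimethylsilyl ketene acetal of 13: (3Z)-4-{[(S,E)-14-(benzyloxy)-1-[dimethyl(phenyl)silyl]tetradec-1-en-3-yl]oxy}-N,N-dimethyl-4-[(trimethylsilyl)oxy]but-3-enamide | C[Si](C)(C)O/C(=C\CC(=O)N(C)C)O[C@@H](CCCCCCCCCCCOCc1ccccc1)/C=C/[Si](C)(C)c1ccccc1 | intermediate
16 | trimethylsilyl (2R,3R,E)-16-(benzyloxy)-2-[2-(dimethylamino)-2-oxoethyl]-3-[dimethyl(phenyl)silyl]hexadec-4-enoate | CN(C)C(=O)C[C@H](C(=O)O[Si](C)(C)C)[C@H]([Si](C)(C)c1ccccc1)/C=C/CCCCCCCCCCCOCc1ccccc1 | intermediate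
17 | (2R,3R,E)-16-(benzyloxy)-2-[2-(dimethylamino)-2-oxoethyl]-3-[dimethyl(phenyl)silyl]hexadec-4-enoic acid | CN(C)C(=O)C[C@H](C(=O)O)[C@H]([Si](C)(C)c1ccccc1)/C=C/CCCCCCCCCCCOCc1ccccc1 | intermediate
18 | (2R,3R)-2-[2-(dimethylamino)-2-oxoethyl]-3-[dimethyl(phenyl)silyl]-16-hydroxyhexadecanoic acid | CN(C)C(=O)C[C@H](C(=O)O)[C@H]([Si](C)(C)c1ccccc1)CCCCCCCCCCCCCO | intermediate
19 | (2S,3R)-2-[2-(dimethylamino)-2-oxoethyl]-3,16-dihydroxyhexadecanoic acid | CN(C)C(=O)C[C@H](C(=O)O)[C@H](O)CCCCCCCCCCCCCO | intermediate
20 | (2R,3S)-2-(13-hydroxytridecyl)-5-oxooxolane-3-carboxylic acid | C1C(=O)O[C@H](CCCCCCCCCCCCCO)[C@H]1C(=O)O | intermediate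
21 | (2R,3S)-2-(13-hydroxytridecyl)-5-oxooxolane-3,4-dicarboxylic acid (C4 not defined) | OC(=O)C1C(=O)O[C@H](CCCCCCCCCCCCCO)[C@H]1C(=O)O | intermediate
22 | (2R,3S)-2-(13-hydroxytridecyl)-4-methylidene-5-oxooxolane-3-carboxylic acid | C=C1C(=O)O[C@H](CCCCCCCCCCCCCO)[C@H]1C(=O)O | intermediate
23 | (2R,3S)-2-(13-acetoxytridecyl)-4-methylidene-5-oxooxolane-3-carboxylic acid | C=C1C(=O)O[C@H](CCCCCCCCCCCCCOC(C)=O)[C@H]1C(=O)O | target

## Step count and least certain steps

Total: 13 steps. Longest linear sequence: 12 steps (steps 1–6 and 8–13); step 7 is a one-step side branch.

Step 9 (key step). The most likely failure is incomplete control of the enolate geometry, so that both ketene acetal isomers rearrange and the product is a mixture at C2. The amide carbonyl can hold lithium and the polar cosolvent may not override it fully. A smaller risk is partial enolization on the amide side. C3 is not at risk, because it depends only on the chair and on the carbinol of 13. The fallback sets the acid-bearing ring carbon by equilibration instead of kinetically. It sets out from 13, which is rearranged without geometry control to give 17 together with its C2 epimer, (2S,3R,E)-16-(benzyloxy)-2-[2-(dimethylamino)-2-oxoethyl]-3-[dimethyl(phenyl)silyl]hexadec-4-enoic acid F1. The mixture is taken through steps 10 and 11. In these, F1 passes through (2S,3R)-2-[2-(dimethylamino)-2-oxoethyl]-3-[dimethyl(phenyl)silyl]-16-hydroxyhexadecanoic acid F2 and (2R,3R)-2-[2-(dimethylamino)-2-oxoethyl]-3,16-dihydroxyhexadecanoic acid F3 to the cis lactone acid (2R,3R)-2-(13-hydroxytridecyl)-5-oxooxolane-3-carboxylic acid F4. The mixture of 20 and F4 is esterified with Me3SiCHN2 in MeOH/toluene to methyl (2R,3R)-2-(13-hydroxytridecyl)-5-oxooxolane-3-carboxylate F5 and methyl (2R,3S)-2-(13-hydroxytridecyl)-5-oxooxolane-3-carboxylate F6. DBU in CH2Cl2 should then epimerize the ester-bearing carbon through its enolate towards the trans ester F6, in which chain and ester no longer eclipse. Hydrolysis of F6 with 2 M HCl in dioxane at 80 °C returns to 20, from where step 12 follows.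

Step 10. The risk is double-bond migration on the palladium surface before saturation. A shift into the C3–C4 position would make a vinylsilane and scramble the silicon-bearing stereocentre on reduction. The fallback separates the two tasks and starts from 17. Diimide generated from 2-nitrobenzenesulfonylhydrazide and Et3N in CH2Cl2 reduces the alkene without any metal hydride, giving (2R,3R)-16-(benzyloxy)-2-[2-(dimethylamino)-2-oxoethyl]-3-[dimethyl(phenyl)silyl]hexadecanoic acid F7. Hydrogenolysis of the benzyl ether of F7 over Pd(OH)2/C (H2, EtOH), now with no alkene present, leads back to 18.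

Step 11. The risk is incomplete conversion of the C–Si bond. The silicon sits on a secondary carbon between a long chain and a branched centre, the neighbouring carboxyl group can tie it up as a cyclic silyl ester once the phenyl group has left, and the brominating medium may start to oxidize the free primary alcohol if the reaction is forced. The fallback changes both the way the phenyl group is removed and the oxidant, and starts from 18. Protodesilylation with HBF4·OEt2 in CH2Cl2 gives (2R,3R)-2-[2-(dimethylamino)-2-oxoethyl]-3-[fluoro(dimethyl)silyl]-16-hydroxyhexadecanoic acid F8. Nucleophilic oxidation of F8 with H2O2, KF and KHCO3 in THF/MeOH gives 19 with retention, and 19 is lactonized with 2 M HCl as in step 11 to 20.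

Step 12. The risks are incomplete carboxylation during the long heating, loss of the new carboxyl group on acidification before the condensation, and migration of the new double bond into the ring if the Mannich stage is prolonged. The fallback avoids the carboxylation and starts from 20. Lithium diisopropylamide (3.2 equiv, THF, −78 °C) forms the carboxylate, the alkoxide and the lactone enolate, which is trapped with dimethyl(methylidene)ammonium iodide to give the Mannich base (2R,3S)-4-[(dimethylamino)methyl]-2-(13-hydroxytridecyl)-5-oxooxolane-3-carboxylic acid F9. Oxidation of F9 with mCPBA (NaHCO3, CH2Cl2) gives the amine oxide 1-[(4S,5R)-4-carboxy-5-(13-hydroxytridecyl)-2-oxooxolan-3-yl]-N,N-dimethylmethanamine N-oxide F10, which undergoes Cope elimination at room temperature to 22.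

## Further compounds

F1 | step 9 | (2S,3R,E)-16-(benzyloxy)-2-[2-(dimethylamino)-2-oxoethyl]-3-[dimethyl(phenyl)silyl]hexadec-4-enoic acid | CN(C)C(=O)C[C@@H](C(=O)O)[C@H]([Si](C)(C)c1ccccc1)/C=C/CCCCCCCCCCCOCc1ccccc1
F2 | step 9 | (2S,3R)-2-[2-(dimethylamino)-2-oxoethyl]-3-[dimethyl(phenyl)silyl]-16-hydroxyhexadecanoic acid | CN(C)C(=O)C[C@@H](C(=O)O)[C@H]([Si](C)(C)c1ccccc1)CCCCCCCCCCCCCO
F3 | step 9 | (2R,3R)-2-[2-(dimethylamino)-2-oxoethyl]-3,16-dihydroxyhexadecanoic acid | CN(C)C(=O)C[C@@H](C(=O)O)[C@H](O)CCCCCCCCCCCCCO
F4 | step 9 | (2R,3R)-2-(13-hydroxytridecyl)-5-oxooxolane-3-carboxylic acid | C1C(=O)O[C@H](CCCCCCCCCCCCCO)[C@@H]1C(=O)O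
F5 | step 9 | methyl (2R,3R)-2-(13-hydroxytridecyl)-5-oxooxolane-3-carboxylate | C1C(=O)O[C@H](CCCCCCCCCCCCCO)[C@@H]1C(=O)OC
F6 | step 9 | methyl (2R,3S)-2-(13-hydroxytridecyl)-5-oxooxolane-3-carboxylate | C1C(=O)O[C@H](CCCCCCCCCCCCCO)[C@H]1C(=O)OC
F7 | step 10 | (2R,3R)-16-(benzyloxy)-2-[2-(dimethylamino)-2-oxoethyl]-3-[dimethyl(phenyl)silyl]hexadecanoic acid | CN(C)C(=O)C[C@H](C(=O)O)[C@H]([Si](C)(C)c1ccccc1)CCCCCCCCCCCCCOCc1ccccc1
F8 | step 11 | (2R,3R)-2-[2-(dimethylamino)-2-oxoethyl]-3-[fluoro(dimethyl)silyl]-16-hydroxyhexadecanoic acid | CN(C)C(=O)C[C@H](C(=O)O)[C@H]([Si](C)(C)F)CCCCCCCCCCCCCO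
F9 | step 12 | (2R,3S)-4-[(dimethylamino)methyl]-2-(13-hydroxytridecyl)-5-oxooxolane-3-carboxylic acid (C4 not defined) | CN(C)CC1C(=O)O[C@H](CCCCCCCCCCCCCO)[C@H]1C(=O)O
F10 | step 12 | 1-[(4S,5R)-4-carboxy-5-(13-hydroxytridecyl)-2-oxooxolan-3-yl]-N,N-dimethylmethanamine N-oxide (C3 of the ring not defined) | C[N+](C)([O-])CC1C(=O)O[C@H](CCCCCCCCCCCCCO)[C@H]1C(=O)O
A1 | alternative 1 | methyl furan-2-carboxylate | COC(=O)c1ccco1
A2 | alternative 1 | ethyl diazoacetate | CCOC(=O)C=[N+]=[N-]
A3 | alternative 1 | 6-ethyl 3-methyl exo-2-oxabicyclo[3.1.0]hex-3-ene-3,6-dicarboxylate, single enantiomer | COC(=O)C1=C[C@H]2[C@@H](O1)[C@@H]2C(=O)OCC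
A4 | alternative 2 | (14R,15R)-15-[(tert-butyldimethylsilyloxy)methyl]-14-hydroxyheptadec-16-yn-1-yl acetate | C#C[C@H](CO[Si](C)(C)C(C)(C)C)[C@H](O)CCCCCCCCCCCCCOC(C)=O
A5 | alternative 2 | carbon monoxide | [C-]#[O+]
A6 | alternative 2 | (4R,5R)-5-(13-acetoxytridecyl)-4-[(tert-butyldimethylsilyloxy)methyl]-3-methylideneoxolan-2-one | C=C1C(=O)O[C@H](CCCCCCCCCCCCCOC(C)=O)[C@H]1CO[Si](C)(C)C(C)(C)C
A7 | alternative 3 | 13-[(2R)-5-oxo-2,5-dihydrofuran-2-yl]tridecyl acetate | C1=CC(=O)O[C@@H]1CCCCCCCCCCCCCOC(C)=O
A8 | alternative 3 | potassium formate | [K+].[O-]C=O
A9 | alternative 3 | (2R,3S)-2-(13-acetoxytridecyl)-5-oxooxolane-3-carboxylic acid | C1C(=O)O[C@H](CCCCCCCCCCCCCOC(C)=O)[C@H]1C(=O)O
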